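**Plan**
- Enabling feature: ring B is a 1,4-benzoquinone with C=O at C2'/C5' and OMe at C3'/C4'. Its only carbon substituent (chroman C3) sits on C1', next to C6'–H. C2'–C3'–C4'–C5' is the carbon square of dimethyl squarate, and C6'≡C1' is a terminal alkyne carried by C3.
- Cuts, in retrosynthetic order: C1'–C2' (ring expansion of a 4-alkynyl-4-hydroxycyclobutenone), C5'–C6' (acetylide plus squarate), C3–C1' (boron-to-carbon 1,2-shift), C3–B (borylation of C3=C4), C4–C4a (propargyl Claisen cascade), O1–C2 (Williamson).
- Forward: ring A is bought and the pyran ring C closes first. The two-carbon unit C1'≡C6' is then put on C3, the four-membered ring is attached, and ring B arises last from it.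
- Stereochemistry: the only stereocentre, C3 (S in the target), is set by ligand-controlled copper-catalysed borylation of the prochiral C3=C4 alkene. It is passed on with retention in the 1,2-metallate shift and is a spectator afterwards.

Key step: step 7

Assumption: the ligand enantiomer written in step 3 is taken to be the one that delivers boron to the alkene face giving the 3R boronic ester. Both ligand enantiomers are sold, so the sense of induction is checked once, by chiroptical comparison at the stage of the natural product, and the antipode is used if needed.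

Step 1
Reactants: 1 2,3,4-trimethoxyphenol; 2 propargyl bromide
Product: 3 1,2,3-trimethoxy-4-(prop-2-yn-1-yloxy)benzene
Conditions: K2CO3, acetone, reflux
Reagents that add atoms: propargyl bromide 2, C#CCBr
Why: Williamson ether synthesis; the phenoxide should displace the primary propargylic bromide by SN2 at oxygen, and nothing else in 1 is nucleophilic.

Step 2
Reactants: 3 1,2,3-trimethoxy-4-(prop-2-yn-1-yloxy)benzene
Product: 5 6,7,8-trimethoxy-2H-chromene, via 2,3,4-trimethoxy-6-(propa-1,2-dien-1-yl)phenol 4 (not isolated)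
Conditions: PhNEt2, 210 °C, Ar
Reagents that add atoms: none
Why: Aromatic propargyl Claisen rearrangement to the only free ortho position gives allenylphenol 4 after tautomerisation, and a [1,5]-hydrogen shift followed by oxa-6π electrocyclisation should close ring C, the standard thermal route from aryl propargyl ethers to 2H-chromenes.

Step 3
Reactants: 5 6,7,8-trimethoxy-2H-chromene; 6 bis(pinacolato)diboron
Product: 7 2-[(3R)-6,7,8-trimethoxy-3,4-dihydro-2H-chromen-3-yl]-4,4,5,5-tetramethyl-1,3,2-dioxaborolane
Conditions: CuCl (5 mol %), (R,R)-QuinoxP* (6 mol %), NaOt-Bu (20 mol %), MeOH (2 equiv), THF, 0 °C to rt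
Reagents that add atoms: bis(pinacolato)diboron 6, CC1(C)OB(OC1(C)C)B1OC(C)(C)C(C)(C)O1
Why: Copper(I)-catalysed enantioselective protoboration (formal hydroboration), known for 2H-chromenes: the ligated Cu–Bpin adds syn across C3=C4 with boron on C3 and copper on the benzylic C4, the C2-symmetric bisphosphine chooses the alkene face and so sets C3 as R, and methanol protonates the C4–Cu bond.

Step 4
Reactants: 7 2-[(3R)-6,7,8-trimethoxy-3,4-dihydro-2H-chromen-3-yl]-4,4,5,5-tetramethyl-1,3,2-dioxaborolane; 8 vinyl bromide
Product: 11 (3R)-3-(1-bromoethenyl)-6,7,8-trimethoxy-3,4-dihydro-2H-chromene, via lithium (1-bromoethenyl)[(3R)-6,7,8-trimethoxychroman-3-yl](pinacolato)borate 9 (not isolated), via 2-{1-bromo-2-iodo-1-[(3R)-6,7,8-trimethoxychroman-3-yl]ethyl}-4,4,5,5-tetramethyl-1,3,2-dioxaborolane 10 (not isolated)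
Conditions: CH2=CHBr (1 M in THF, excess), LDA added last, THF, −78 °C; I2, MeOH, −78 °C; NaOMe, −78 °C to rt
Reagents that add atoms: vinyl bromide 8, C=CBr
Why: Zweifel-type olefination of a secondary pinacol boronic ester: LDA lithiates vinyl bromide in the presence of 7, the 1-bromovinyl anion binds to boron (9), iodine activates the alkene and triggers the 1,2-shift of C3 from boron to carbon with retention of configuration (10), and methoxide-induced anti-elimination of boron and iodide should leave 11 with the C3–C1' bond in place, all stages up to the shift being run at −78 °C so that the ate complex has no time to lose the β-aryloxide.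

Step 5
Reactants: 11 (3R)-3-(1-bromoethenyl)-6,7,8-trimethoxy-3,4-dihydro-2H-chromene
Product: 12 (3S)-3-ethynyl-6,7,8-trimethoxy-3,4-dihydro-2H-chromene
Conditions: TBAF·3H2O, DMF, 60 °C
Reagents that add atoms: none
Why: Fluoride-induced E2 dehydrobromination of a 2-bromo-1-alkene to the 1-alkyne; wet TBAF is too weak a base to remove the C3–H, so allene formation, epimerisation and opening of the pyran ring should not intervene (the descriptor changes from R to S only through the CIP ranking).

Step 6
Reactants: 12 (3S)-3-ethynyl-6,7,8-trimethoxy-3,4-dihydro-2H-chromene; 13 dimethyl squarate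
Product: 16 4-hydroxy-2,3-dimethoxy-4-{[(3S)-6,7,8-trimethoxychroman-3-yl]ethynyl}cyclobut-2-en-1-one (both carbinol epimers), via lithium [(3S)-6,7,8-trimethoxychroman-3-yl]acetylide 14 (not isolated), via lithium alkoxide of the adduct 15 (not isolated)
Conditions: n-BuLi (1.0 equiv), THF, −78 °C; cannulated into 13 (1.2 equiv), THF, −78 °C; sat. aq NH4Cl, −78 °C
Reagents that add atoms: dimethyl squarate 13, COC1=C(OC)C(=O)C1=O
Why: 1,2-Addition of a lithium acetylide to one of the two equivalent carbonyl groups of a squarate diester, run by inverse addition at −78 °C so that only one addition occurs; the new carbinol centre is not controlled and need not be, because it becomes the planar C5' carbonyl carbon in step 7.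

Step 7
Reactants: 16 4-hydroxy-2,3-dimethoxy-4-{[(3S)-6,7,8-trimethoxychroman-3-yl]ethynyl}cyclobut-2-en-1-one
Product: 19 abruquinone B, 2,3-dimethoxy-5-[(3S)-6,7,8-trimethoxy-3,4-dihydro-2H-chromen-3-yl]cyclohexa-2,5-diene-1,4-dione, via (3Z)-4-hydroxy-2,3-dimethoxy-6-[(3S)-6,7,8-trimethoxychroman-3-yl]hexa-1,3-dien-5-yn-1-one 17 (not isolated), via 4-hydroxy-2,3-dimethoxy-6-[(3S)-6,7,8-trimethoxychroman-3-yl]phenoxyl-5-yl diradical 18 (not isolated)
Conditions: p-xylene (0.01 M, degassed), 138 °C, Ar; then concentration in air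
Reagents that add atoms: none
Why: Heating opens the cyclobutenone by a 4π conrotatory electrocyclic reaction that breaks the C2'–C5' σ-bond and releases the ring strain; the hydroxyl donor turns outward, so the alkynyl group turns inward and the (Z)-enynylketene 17 holds ketene and alkyne on the same side, whichever carbinol epimer of 16 is used. The electrophilic ketene carbon C2' then bonds to the distal, chroman-bearing alkyne carbon C1' (6-endo-dig with respect to the alkyne, the Moore cyclisation, ketene counterpart of the Myers–Saito closure) and gives the aromatic phenoxyl/σ-aryl diradical 18. The σ-radical at C6' takes up the hydrogen of the C5' hydroxyl, directly or by relay between molecules, which leaves both carbonyl groups of quinone 19 without any oxidant, so the tetra-alkoxy ring A is never at risk. The closest known reaction type is the thermal ring expansion of 4-alkynyl-4-hydroxy-2,3-dialkoxycyclobutenones made from squarate esters to 2,3-dialkoxy-1,4-benzoquinones. The selectivity needed is six-membered against five-membered (5-exo-dig) closure: the group on C1' is a plain secondary alkyl that cannot stabilise the exocyclic vinyl radical of the five-membered path, the six-membered path gains aromaticity, and the free hydroxyl supplies the hydrogen. No stereocentre is formed, the carbinol centre vanishes, and C3 is carried through as S, because it is propargylic and non-enolisable in 16 and its neighbouring C–H bonds could reach the C6' radical only through strained 1,3- or 1,4-hydrogen shifts.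

**Compound list**
1 | 2,3,4-trimethoxyphenol | COc1ccc(O)c(OC)c1OC | starting material
2 | propargyl bromide | C#CCBr | starting material
3 | 1,2,3-trimethoxy-4-(prop-2-yn-1-yloxy)benzene | C#CCOc1ccc(OC)c(OC)c1OC | intermediate
4 | 2,3,4-trimethoxy-6-(propa-1,2-dien-1-yl)phenol | C=C=Cc1cc(OC)c(OC)c(OC)c1O | intermediate
5 | 6,7,8-trimethoxy-2H-chromene | COc1cc2C=CCOc2c(OC)c1OC | intermediate
6 | bis(pinacolato)diboron | CC1(C)OB(OC1(C)C)B1OC(C)(C)C(C)(C)O1 | starting material
7 | 2-[(3R)-6,7,8-trimethoxy-3,4-dihydro-2H-chromen-3-yl]-4,4,5,5-tetramethyl-1,3,2-dioxaborolane | CC1(C)OB(OC1(C)C)[C@H]2COc3c(cc(OC)c(OC)c3OC)C2 | intermediate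
8 | vinyl bromide | C=CBr | starting material
9 | lithium (1-bromoethenyl)[(3R)-6,7,8-trimethoxychroman-3-yl](pinacolato)borate | [Li+].C=C(Br)[B-]1(OC(C)(C)C(C)(C)O1)[C@H]2COc3c(cc(OC)c(OC)c3OC)C2 | intermediate
10 | 2-{1-bromo-2-iodo-1-[(3R)-6,7,8-trimethoxychroman-3-yl]ethyl}-4,4,5,5-tetramethyl-1,3,2-dioxaborolane (side-chain carbon of no consequence) | ICC(Br)(B1OC(C)(C)C(C)(C)O1)[C@H]2COc3c(cc(OC)c(OC)c3OC)C2 | intermediate
11 | (3R)-3-(1-bromoethenyl)-6,7,8-trimethoxy-3,4-dihydro-2H-chromene | C=C(Br)[C@H]2COc3c(cc(OC)c(OC)c3OC)C2 | intermediate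
12 | (3S)-3-ethynyl-6,7,8-trimethoxy-3,4-dihydro-2H-chromene | C#C[C@H]2COc3c(cc(OC)c(OC)c3OC)C2 | intermediate
13 | dimethyl squarate (3,4-dimethoxycyclobut-3-ene-1,2-dione) | COC1=C(OC)C(=O)C1=O | starting material
14 | lithium [(3S)-6,7,8-trimethoxychroman-3-yl]acetylide | [Li]C#C[C@H]2COc3c(cc(OC)c(OC)c3OC)C2 | intermediate
15 | lithium 2,3-dimethoxy-4-oxo-1-{[(3S)-6,7,8-trimethoxychroman-3-yl]ethynyl}cyclobut-2-en-1-olate | [Li+].COC1=C(OC)C([O-])(C#C[C@H]2COc3c(cc(OC)c(OC)c3OC)C2)C1=O | intermediate
16 | 4-hydroxy-2,3-dimethoxy-4-{[(3S)-6,7,8-trimethoxychroman-3-yl]ethynyl}cyclobut-2-en-1-one (both carbinol epimers) | COC1=C(OC)C(O)(C#C[C@H]2COc3c(cc(OC)c(OC)c3OC)C2)C1=O | intermediate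
17 | (3Z)-4-hydroxy-2,3-dimethoxy-6-[(3S)-6,7,8-trimethoxychroman-3-yl]hexa-1,3-dien-5-yn-1-one (enynylketene) | O=C=C(OC)/C(OC)=C(/O)C#C[C@H]1COc2c(cc(OC)c(OC)c2OC)C1 | intermediate
18 | 4-hydroxy-2,3-dimethoxy-6-[(3S)-6,7,8-trimethoxychroman-3-yl]phenoxyl-5-yl diradical (O-radical on the C2' oxygen, σ-radical on C6') | COc1c(OC)c(O)[c]c([C@H]2COc3c(cc(OC)c(OC)c3OC)C2)c1[O] | intermediate
19 | abruquinone B, 2,3-dimethoxy-5-[(3S)-6,7,8-trimethoxy-3,4-dihydro-2H-chromen-3-yl]cyclohexa-2,5-diene-1,4-dione | COC1=C(OC)C(=O)C([C@H]2COc3c(cc(OC)c(OC)c3OC)C2)=CC1=O | target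

Total step count: 7. Longest linear sequence: 7 steps (1 to 19).

**Steps most likely to fail**

**Step 4.**
- What may go wrong: the lithiated vinyl bromide may decay before the hindered secondary boron centre captures it. The ate complex may open the pyran ring by β-elimination of the aryloxide, since C3–B and C2–O1 can stand anti-periplanar. Iodine may also attack ring A.
- Fallback, from 7 back to 12: the two alkyne carbons are brought in one at a time.
- Matteson homologation of 7 (BrCH2Cl, n-BuLi, THF, −78 °C to rt, retention at C3) should give the homologous boronic ester 2-{[(3R)-6,7,8-trimethoxychroman-3-yl]methyl}-4,4,5,5-tetramethyl-1,3,2-dioxaborolane F1.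
- Oxidation (NaBO3·4H2O, THF–H2O) should give the primary alcohol [(3S)-6,7,8-trimethoxychroman-3-yl]methanol F2.
- Buffered Dess–Martin oxidation (NaHCO3, CH2Cl2, 0 °C) should give the aldehyde (3R)-6,7,8-trimethoxychroman-3-carbaldehyde F3.
- Corey–Fuchs olefination under neutral conditions (CBr4, PPh3, CH2Cl2, 0 °C) should give the dibromoalkene (3S)-3-(2,2-dibromoethenyl)-6,7,8-trimethoxychroman F4.
- n-BuLi (2 equiv, THF, −78 °C) should convert F4 into acetylide 14, which is protonated to 12 or taken straight into step 6.
- This path needs neither iodine nor a vinylic carbenoid. If ring opening of C3 ate complexes as such is the cause, the boron-free path under step 3 takes over.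

**Step 7.**
- What may go wrong: five-membered closure may compete, and the σ-radical may take hydrogen from the solvent or add to other molecules. Long heating may erode C3 through tautomerisation of the alkylquinone.
- Fallback, from 12 to 19: the squarate disconnection is kept, but the diradical closure is exchanged for a concerted one at the hydroquinone oxidation level.
- Hydrozirconation–iodination of 12 (Cp2Zr(H)Cl, THF, rt; I2, 0 °C) should give the vinyl iodide (3S)-3-[(E)-2-iodoethenyl]-6,7,8-trimethoxychroman F5.
- Iodine–lithium exchange (t-BuLi, Et2O, −78 °C) and addition to 13 should give the alkenylcyclobutenone 4-hydroxy-2,3-dimethoxy-4-{(E)-2-[(3S)-6,7,8-trimethoxychroman-3-yl]ethenyl}cyclobut-2-en-1-one F6.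
- Heating F6 (toluene, 110 °C) should bring about 4π opening and 6π electrocyclic closure of C2'–C1', for which no five-membered alternative exists. Tautomerisation then gives the hydroquinone 2,3-dimethoxy-5-[(3S)-6,7,8-trimethoxychroman-3-yl]benzene-1,4-diol F7.
- Ag2O (Et2O, rt) or air should oxidise F7 to 19 at a potential far below that needed to touch ring A.

**Step 3.**
- What may go wrong: the donor groups of ring A make the styrene-type alkene electron-rich, so borylcupration may be slow and facial selectivity poor. Any insertion with reversed regiochemistry would place copper β to the aryloxide and open the ring.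
- Fallback, from 1 back to 12: a boron-free path with C3 set by asymmetric hydrogenation.
- ortho-Formylation of 1 (MgCl2, Et3N, paraformaldehyde, MeCN, reflux) should give the salicylaldehyde 2-hydroxy-3,4,5-trimethoxybenzaldehyde F8.
- DABCO-promoted Baylis–Hillman annulation with acrylonitrile (reflux) should give the nitrile 6,7,8-trimethoxy-2H-chromene-3-carbonitrile F9.
- Hydrolysis (aq NaOH, reflux; then HCl) should give the unsaturated acid 6,7,8-trimethoxy-2H-chromene-3-carboxylic acid F10.
- Hydrogenation with a chiral iridium spiro-phosphine–oxazoline or Ru–BINAP catalyst (H2, MeOH, Et3N) should give the saturated acid (3R)-6,7,8-trimethoxychroman-3-carboxylic acid F11.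
- BH3·THF should reduce F11 to the alcohol F2, which goes on through F3 and F4 to 12 as described under step 4.

**Further compounds**
F1 | step 4 | 2-{[(3R)-6,7,8-trimethoxychroman-3-yl]methyl}-4,4,5,5-tetramethyl-1,3,2-dioxaborolane | CC1(C)OB(OC1(C)C)C[C@H]2COc3c(cc(OC)c(OC)c3OC)C2
F2 | step 4 | [(3S)-6,7,8-trimethoxychroman-3-yl]methanol | OC[C@H]2COc3c(cc(OC)c(OC)c3OC)C2
F3 | step 4 | (3R)-6,7,8-trimethoxychroman-3-carbaldehyde | O=C[C@H]2COc3c(cc(OC)c(OC)c3OC)C2
F4 | step 4 | (3S)-3-(2,2-dibromoethenyl)-6,7,8-trimethoxychroman | BrC(Br)=C[C@H]2COc3c(cc(OC)c(OC)c3OC)C2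
F5 | step 7 | (3S)-3-[(E)-2-iodoethenyl]-6,7,8-trimethoxychroman | I/C=C/[C@H]2COc3c(cc(OC)c(OC)c3OC)C2
F6 | step 7 | 4-hydroxy-2,3-dimethoxy-4-{(E)-2-[(3S)-6,7,8-trimethoxychroman-3-yl]ethenyl}cyclobut-2-en-1-one | COC1=C(OC)C(O)(/C=C/[C@H]2COc3c(cc(OC)c(OC)c3OC)C2)C1=O
F7 | step 7 | 2,3-dimethoxy-5-[(3S)-6,7,8-trimethoxychroman-3-yl]benzene-1,4-diol | COc1c(OC)c(O)c([C@H]2COc3c(cc(OC)c(OC)c3OC)C2)cc1O
F8 | step 3 | 2-hydroxy-3,4,5-trimethoxybenzaldehyde | COc1cc(C=O)c(O)c(OC)c1OC
F9 | step 3 | 6,7,8-trimethoxy-2H-chromene-3-carbonitrile | N#CC1=Cc2cc(OC)c(OC)c(OC)c2OC1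
F10 | step 3 | 6,7,8-trimethoxy-2H-chromene-3-carboxylic acid | OC(=O)C1=Cc2cc(OC)c(OC)c(OC)c2OC1
F11 | step 3 | (3R)-6,7,8-trimethoxychroman-3-carboxylic acid | OC(=O)[C@H]2COc3c(cc(OC)c(OC)c3OC)C2
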